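Remark on the chemistry: ring A is the monobromo ring (hydroxyl on C1, bridging oxygen on C2, bromine on C4) and ring B the tribromo ring (hydroxyl on C1, bridging oxygen on C2, bromine on C3, C4 and C6); these locants are kept for all precursors, and the target has no stereocentre.

## Structural features

The target is a diaryl ether in which two benzene rings are joined through a single oxygen; it has no further ring and no stereocentre. Ring A is a phenol with the hydroxyl on C1, the bridging oxygen on C2 and one bromine on C4, para to the hydroxyl. Ring B carries its hydroxyl on C1, the bridging oxygen on C2 and bromine on C3, C4 and C6, so that only C5 bears hydrogen and each ring is a catechol mono-aryl ether with the hydroxyl ortho to the ether oxygen. The four aryl bromides rule out late palladium or copper coupling, halogen–metal exchange and hydrogenolysis, and the free phenols are prone to over-bromination and oxidation. The real difficulty is regiochemical: C4 and C6 of ring B lie para and ortho to the ring B hydroxyl and can come from phenol-directed bromination, whereas the bromine on C3 is meta to that hydroxyl and cannot. Ring A must keep C6, the open carbon ortho to its hydroxyl, free of bromine, so the two hydroxyls have to be distinguished during the halogenation. The key step exploits the oxygen on C1 of ring A and the oxygen on C1 of ring B: each can begin as a carbonyl substituent (an acetyl group on ring A, a formyl group on ring B that also activates the SNAr building the ether) and is then converted into the C1–O bond by aryl migration, which leaves two esters of unequal lability.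

## Logic of the disconnections

8 to 7: the acyl–oxygen bond on the C1 oxygen of ring A is put back, so that the ring A hydroxyl stays an acetate until the end. The acetate keeps ring A less reactive than ring B while the halogen is introduced. The forward step must cleave one aryl ester without touching four aryl bromides, which mild acid methanolysis should do.

7 to 6: the C4–Br and C6–Br bonds of ring B are cut. They lie para and ortho to the ring B hydroxyl, the positions that a free phenol brominates. Two of the four bromines leave the problem, while the C3 bromine, out of reach of this directing effect, is kept. The forward step needs a free hydroxyl on ring B, an acylated oxygen on ring A and no more than two equivalents of the halogen.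

6 to 5: the ring B hydroxyl is traced back to its formate. 5 is what the oxidation delivers, and a formate is far more labile than an acetate. The forward step must remove the formyl group while the acetyl group neither leaves nor moves.

5 to 3 (through 4): the C1–O bonds of ring A and of ring B are cut and the C1–C(carbonyl) bonds reinstated, an acetyl group on ring A and a formyl group on ring B. The donor oxygen of ring B becomes an acceptor group ortho to the ether carbon, which is what an SNAr ether synthesis needs, and the ketone/aldehyde difference becomes the later acetate/formate difference. 3 is reachable from two purchasable arenes. The forward step requires aryl migration at both carbonyl groups, in preference to hydride on ring B and to methyl on ring A, under conditions that spare the formate.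

3 to 1 and 2: the bond between the bridging oxygen and C2 of ring B is cut. That carbon is flanked by the formyl group and the C3 bromine, so it is the better electrophilic site when it carries fluorine, and the oxygen on ring A is the less hindered, more basic nucleophile. The opposite polarity would pair a phenoxide flanked by formyl and bromine with a fluoride activated only by a ketone, which is the weaker combination. Both bromines of 3 are bought in place. The forward step must join the rings with a base mild enough not to condense the methyl ketone with the aldehyde.

## Other disconnections considered

Alternative 1: The cut runs through the C2–C3 and C5–C6 bonds of ring A, so that this ring is assembled from an aryloxy ketone and a three-carbon enal. In the forward key step 1-(2,3,5-tribromo-6-methoxyphenoxy)propan-2-one A1 and prop-2-enal A2 would be combined under secondary-amine catalysis. Enamine Michael addition of the oxygen-bearing carbon of A1 to A2, followed by aldol condensation of the methyl group onto the aldehyde, should close the carbocycle and give racemic 6-(2,3,5-tribromo-6-methoxyphenoxy)cyclohex-2-en-1-one A3.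

- In its favour: no SNAr and no peracid are needed, so there is no migratory-aptitude question, and on that point it is better than the chosen plan. The ring B oxygen is a methyl ether that cannot migrate or fall off, which is also a better point. The annulation is mild and metal-free, equal to the SNAr in that respect.
- Against it: A1 presupposes 2,3,5-tribromo-6-methoxyphenol A4. Two of the bromines of A4 lie ortho and para to the methylated oxygen and the carbon para to its free hydroxyl is unsubstituted, a pattern that direct bromination of a guaiacol would not give, so A4 needs several steps with an exchange of protecting groups.
- A3 is one oxidation level below a phenol and must be dehydrogenated to 2-(2,3,5-tribromo-6-methoxyphenoxy)phenol A5. The aryloxy group of A3 sits alpha to the carbonyl as a good leaving group, so its loss could compete.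
- Ring A of A5 must then be monobrominated para to its hydroxyl with an ortho carbon left open, and the methyl ether cleaved.
- Comparison: structurally the alternative constructs a benzene ring that can be bought fully substituted, while the chosen plan makes only C–O bonds. The stereocentre of A3 is made only to be destroyed. In step count it would need at least eight operations against five.

Alternative 2: The cut is on ring B at O–C2 and C3–Br, both formed across an aryne, with C1 carried as a C–B bond. In the forward key step 2-iodo-6-(4,4,5,5-tetramethyl-1,3,2-dioxaborolan-2-yl)phenyl trifluoromethanesulfonate A6 would be treated with iPrMgCl·LiCl in the presence of the aryloxide of 5-bromo-2-methoxyphenol A7. The aryloxide should add to the aryne carbon next to boron, and the aryl Grignard reagent so formed would be trapped by a perhaloethane bromine donor (BrCl2C–CCl2Br). The product would be 2-[3-bromo-2-(5-bromo-2-methoxyphenoxy)phenyl]-4,4,5,5-tetramethyl-1,3,2-dioxaborolane A8. C–B oxidation of A8 would then give 3-bromo-2-(5-bromo-2-methoxyphenoxy)phenol A9, the methyl ether counterpart of 6, and dibromination followed by O-demethylation with BBr3 would finish.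

- In its favour: the ether bond and the meta bromine are set in one operation, with regiochemistry fixed by boron. The hydroxyl is unmasked by C–B oxidation, which has no hydride-versus-aryl question, a better point than the chosen plan. The methyl ether on ring A is more robust than an acetate, also better. A7 is bought with the ring A bromine in place, which is equal.
- Against it: an aryloxide is a weak aryne nucleophile and must compete with the isopropyl Grignard reagent. Addition next to boron is better founded for amines than for oxygen nucleophiles. The aryl Grignard reagent must survive next to a boronate and in the presence of aryl bromides. A6 needs a synthesis of its own.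
- The anisole ring A of A9 is less deactivated toward bromine than the acetate ring of 6, and the route ends with BBr3.
- Comparison: the alternative is more convergent at ring B, but it rests on a three-component organometallic step at low temperature where the chosen plan uses an SNAr and a peracid. It would need about seven steps in the longest line against five.

Alternative 3: The cut goes through the aromaticity of ring B and its C4–Br and C6–Br bonds, so that ring B derives from a six-membered cyclic 1,3-diketone. 2-Diazocyclohexane-1,3-dione A10 and A7 would give 2-(5-bromo-2-methoxyphenoxy)cyclohexane-1,3-dione A11 by Rh2(OAc)4-catalysed O–H insertion. Conversion of one carbonyl group of A11 into the vinyl bromide would give 3-bromo-2-(5-bromo-2-methoxyphenoxy)cyclohex-2-en-1-one A12. In the forward key step three equivalents of Br2 would brominate A12 next to the carbonyl, HBr would be lost, and the dienone would tautomerise to A9. The new hydroxyl would then direct two more bromines to C4 and C6, giving 3,4,6-tribromo-2-(5-bromo-2-methoxyphenoxy)phenol A13. BBr3 would cleave the methyl ether of A13 to complete the synthesis.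

- In its favour: the whole ring B pattern comes from one cheap symmetric dione, and the C3 bromine is placed unambiguously by the vinyl bromide. No migratory aptitude is involved, which is better. The methyl ether is robust, which is also better.
- Against it: A10 is a diazo compound and its preparation needs a sulfonyl azide, which is a safety cost. The O–H insertion and the bromide formation on the 2-aryloxy dione A11 are less routine than an SNAr.
- Three equivalents of Br2 and the HBr they release act on a substrate whose anisole ring A is not deactivated. In the chosen plan ring A is an aryl acetate and should resist better.
- Comparison: both routes end with phenol-directed bromination of the same type of ring B intermediate, an equal point. The step count would be five, equal to the chosen plan. The chosen plan buys both of its pre-placed bromines and avoids diazo chemistry and BBr3.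

Key step: step 2

## Route

Step 1
Reactants: 1 1-(4-bromo-2-hydroxyphenyl)ethan-1-one; 2 3-bromo-2-fluorobenzaldehyde
Product: 3 2-(2-acetyl-5-bromophenoxy)-3-bromobenzaldehyde
Conditions: K2CO3 (1.5 equiv), DMF, 70 °C
Reagents that add atoms: none
Why: SNAr by addition–elimination: the fluoride of 2 is ortho to the formyl group, which stabilises the Meisenheimer adduct, and is displaced far faster than either bromide; the phenoxide of 1 is the less hindered and more basic oxygen nucleophile of the two possible pairings. Moderate temperature, a weak base and a slight excess of 2 should hold back carbonate-promoted aldol condensation of the methyl ketone with the aldehyde.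

Step 2
Reactants: 3 2-(2-acetyl-5-bromophenoxy)-3-bromobenzaldehyde
Product: 5 4-bromo-2-(2-bromo-6-formyloxyphenoxy)phenyl acetate, via keto formate 4 (not isolated)
Conditions: mCPBA (3 equiv, predried in CH2Cl2), TFA (0.5 equiv), CH2Cl2, 0 °C to rt, dark
Reagents that add atoms: 3-chloroperoxybenzoic acid (mCPBA), O=C(OO)c1cccc(Cl)c1
Why: Twofold Baeyer–Villiger oxidation, which for the aldehyde is the formate-forming variant known as the first stage of a Dakin oxidation. The peracid adds to each activated carbonyl group to give a Criegee adduct, and the substituent antiperiplanar to the breaking O–O bond that best carries positive charge moves from carbon to oxygen. On ring B the migrating carbon C1 has the bridging oxygen ortho to it, whose lone pair stabilises the bridged transition state, so aryl should win over hydride and the formate should form and not the benzoic acid; on ring A the same ortho oxygen should put aryl ahead of methyl and give the acetate and not the methyl ester. The aldehyde reacts first, so keto formate 4 is passed through, and TFA is present to speed up the slower aryl ketone. No ring is closed and no stereocentre is made. The step needs migratory selectivity (aryl at both sites) and chemoselectivity (formate kept, arenes untouched): the first rests on the ortho aryloxy donor of each ring, the second on dried peracid, the absence of water and base, and the bromines, which make both rings poor substrates for electrophilic oxygen. The closest known reaction type is the peracid oxidation of ortho-alkoxy and ortho-aryloxy benzaldehydes and acetophenones to aryl formates and acetates.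

Step 3
Reactants: 5 4-bromo-2-(2-bromo-6-formyloxyphenoxy)phenyl acetate
Product: 6 4-bromo-2-(2-bromo-6-hydroxyphenoxy)phenyl acetate
Conditions: NaHCO3 (0.2 equiv), MeOH/CH2Cl2, 0 °C
Reagents that add atoms: none
Why: Transesterification: an aryl formate, with no alpha substituent and a more electrophilic carbonyl, should be methanolysed far faster than an aryl acetate. At 0 °C with a base too weak to ionise the new phenol appreciably, the acetate on ring A should neither be lost nor shift to the ring B oxygen; 6 is taken on without delay.

Step 4
Reactants: 6 4-bromo-2-(2-bromo-6-hydroxyphenoxy)phenyl acetate
Product: 7 4-bromo-2-(2,3,5-tribromo-6-hydroxyphenoxy)phenyl acetate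
Conditions: Br2 (2.05 equiv), NaOAc (2.2 equiv), AcOH, rt
Reagents that add atoms: bromine, BrBr
Why: Electrophilic aromatic bromination directed by the free hydroxyl of ring B to its para carbon C4 and its only open ortho carbon C6, both also ortho or para to the C3 bromine. Ring A, carrying an acetoxy group and a bromine, should be much less reactive; the bromine charge is limited to two equivalents and NaOAc takes up HBr so that the acetate is not cleaved.

Step 5
Reactants: 7 4-bromo-2-(2,3,5-tribromo-6-hydroxyphenoxy)phenyl acetate
Product: 8 3,4,6-tribromo-2-(5-bromo-2-hydroxyphenoxy)phenol
Conditions: HCl (cat.), MeOH, 40 °C
Reagents that add atoms: none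
Why: Acid-catalysed transesterification of the aryl acetate with methanol; the medium is neither basic nor oxidising, so the diaryl ether, the four aryl bromides and the two phenols should be unaffected.

## Compound list

1 | 1-(4-bromo-2-hydroxyphenyl)ethan-1-one | CC(=O)c1ccc(Br)cc1O | starting material
2 | 3-bromo-2-fluorobenzaldehyde | O=Cc1cccc(Br)c1F | starting material
3 | 2-(2-acetyl-5-bromophenoxy)-3-bromobenzaldehyde | CC(=O)c1ccc(Br)cc1Oc1c(C=O)cccc1Br | intermediate
4 | 2-(2-acetyl-5-bromophenoxy)-3-bromophenyl formate (keto formate) | CC(=O)c1ccc(Br)cc1Oc1c(OC=O)cccc1Br | intermediate
5 | 4-bromo-2-(2-bromo-6-formyloxyphenoxy)phenyl acetate | CC(=O)Oc1ccc(Br)cc1Oc1c(OC=O)cccc1Br | intermediate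
6 | 4-bromo-2-(2-bromo-6-hydroxyphenoxy)phenyl acetate | CC(=O)Oc1ccc(Br)cc1Oc1c(O)cccc1Br | intermediate
7 | 4-bromo-2-(2,3,5-tribromo-6-hydroxyphenoxy)phenyl acetate | CC(=O)Oc1ccc(Br)cc1Oc1c(O)c(Br)cc(Br)c1Br | intermediate
8 | 3,4,6-tribromo-2-(5-bromo-2-hydroxyphenoxy)phenol | Oc1ccc(Br)cc1Oc1c(O)c(Br)cc(Br)c1Br | target

## Step count and least certain steps

Total step count: 5. Longest linear sequence: 5 steps (from 1 or 2 to 8).

Step 2 (key step). The two oxidations are likely to run at very different rates. The aldehyde should be consumed early, while the aryl methyl ketone, crowded by the ortho aryloxy group, reacts slowly. Long exposure to peracid and acid invites loss of the formyl group and oxidation of the phenol so exposed. In addition, while ring A is still a ketone the bridging oxygen is partly drained by the acetyl group, which may let hydride migration compete with aryl migration at the aldehyde.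

The fallback separates the two migrations and places the bromination between them; it sets out from 3 and comes back to the route at 7. One equivalent of mCPBA at 0 °C without acid should stop at keto formate 4, which is now isolated. NaHCO3 in MeOH then gives 1-[4-bromo-2-(2-bromo-6-hydroxyphenoxy)phenyl]ethan-1-one F1, with no second ester present to be lost. Br2 and NaOAc in AcOH give 1-[4-bromo-2-(2,3,5-tribromo-6-hydroxyphenoxy)phenyl]ethan-1-one F2; ring A is protected here by the acetyl group itself, a stronger deactivator than an acetate. Baeyer–Villiger oxidation of the remaining ketone (mCPBA, TFA, CH2Cl2, rt to reflux) can then be forced, because no formate is present and the free phenol is an electron-poor tribromophenol, and it gives 7.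

Step 1. Carbonate-promoted aldol condensation between the methyl ketone and the aldehyde is the main danger. It could occur within 3 or between 3 and 1 and would divert material into chalcone-type products, because the substitution needs heat in a dipolar solvent.

The fallback masks the ketone as an alcohol; it sets out from 1 and comes back to the route at 3. NaBH4 in MeOH reduces 1 to racemic 5-bromo-2-(1-hydroxyethyl)phenol F3. The same SNAr with 2 (K2CO3, DMF) then has no enolisable ketone present and gives racemic 3-bromo-2-[5-bromo-2-(1-hydroxyethyl)phenoxy]benzaldehyde F4. Dess–Martin periodinane in CH2Cl2 oxidises the secondary benzylic alcohol, leaves the aldehyde alone and gives 3.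

Step 3. The acetate may be lost along with the formate, or the acetyl group may transfer under base from the ring A oxygen to the newly freed ring B oxygen, since both oxygens sit ortho to the same bridging oxygen. Either event would leave ring A unprotected in the bromination.

The fallback gives up the separate basic step; it sets out from 5 and comes back to the route at 7. 5 is treated with Br2 (2.05 equiv) and catalytic HBr in MeOH/CH2Cl2 at 0 °C. Acid-catalysed methanolysis of the formate, much faster than that of the acetate, releases 6, which is brominated as it forms and is not isolated. No phenoxide is present to carry an acyl shift. No compound outside the compound list arises, so the entry for this fallback is F0.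

## Further compounds

F1 | step 2 | 1-[4-bromo-2-(2-bromo-6-hydroxyphenoxy)phenyl]ethan-1-one | CC(=O)c1ccc(Br)cc1Oc1c(O)cccc1Br
F2 | step 2 | 1-[4-bromo-2-(2,3,5-tribromo-6-hydroxyphenoxy)phenyl]ethan-1-one | CC(=O)c1ccc(Br)cc1Oc1c(O)c(Br)cc(Br)c1Br
F3 | step 1 | 5-bromo-2-(1-hydroxyethyl)phenol (racemic) | CC(O)c1ccc(Br)cc1O
F4 | step 1 | 3-bromo-2-[5-bromo-2-(1-hydroxyethyl)phenoxy]benzaldehyde (racemic) | CC(O)c1ccc(Br)cc1Oc1c(C=O)cccc1Br
F0 | step 3 | none | none
A1 | alternative 1 | 1-(2,3,5-tribromo-6-methoxyphenoxy)propan-2-one | CC(=O)COc1c(OC)c(Br)cc(Br)c1Br
A2 | alternative 1 | prop-2-enal | C=CC=O
A3 | alternative 1 | 6-(2,3,5-tribromo-6-methoxyphenoxy)cyclohex-2-en-1-one (racemic) | O=C1C=CCCC1Oc1c(OC)c(Br)cc(Br)c1Br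
A4 | alternative 1 | 2,3,5-tribromo-6-methoxyphenol | Oc1c(OC)c(Br)cc(Br)c1Br
A5 | alternative 1 | 2-(2,3,5-tribromo-6-methoxyphenoxy)phenol | Oc1ccccc1Oc1c(OC)c(Br)cc(Br)c1Br
A6 | alternative 2 | 2-iodo-6-(4,4,5,5-tetramethyl-1,3,2-dioxaborolan-2-yl)phenyl trifluoromethanesulfonate | CC1(C)OB(OC1(C)C)c1cccc(I)c1OS(=O)(=O)C(F)(F)F
A7 | alternative 2 | 5-bromo-2-methoxyphenol | COc1ccc(Br)cc1O
A8 | alternative 2 | 2-[3-bromo-2-(5-bromo-2-methoxyphenoxy)phenyl]-4,4,5,5-tetramethyl-1,3,2-dioxaborolane | COc1ccc(Br)cc1Oc1c(Br)cccc1B1OC(C)(C)C(C)(C)O1
A9 | alternative 2 | 3-bromo-2-(5-bromo-2-methoxyphenoxy)phenol | COc1ccc(Br)cc1Oc1c(O)cccc1Br
A10 | alternative 3 | 2-diazocyclohexane-1,3-dione | O=C1CCCC(=O)C1=[N+]=[N-]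
A11 | alternative 3 | 2-(5-bromo-2-methoxyphenoxy)cyclohexane-1,3-dione | COc1ccc(Br)cc1OC1C(=O)CCCC1=O
A12 | alternative 3 | 3-bromo-2-(5-bromo-2-methoxyphenoxy)cyclohex-2-en-1-one | COc1ccc(Br)cc1OC1=C(Br)CCCC1=O
A13 | alternative 3 | 3,4,6-tribromo-2-(5-bromo-2-methoxyphenoxy)phenol | COc1ccc(Br)cc1Oc1c(O)c(Br)cc(Br)c1Br
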